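**Route overview**

Numbering: C1 (CH2Cl), C2 (CBr, methyl), C3 (CHOH), C4, C5–C6 (oxirane, methyl on C6), C7 (CCl), C8 (=CHBr).
Retrosynthesis: the two oxirane C–O bonds are cut first (back to an E-C5=C6 alkene), then C2–Br and C1–Cl together (back to a C1=C2 isopropenyl group), then C7–Cl, then C7=C8 (back to an aldehyde at C7), and last C3–C4.
The feature that allows the key step is the C3 carbinol: it is allylic to the 1,1-disubstituted C1=C2 alkene and only homoallylic to C5=C6, so the same hydroxyl can first steer the bromochlorination and later the closure of the only ring, the oxirane.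
Forward: a vinylogous aldol joins methacrolein (C1–C3) to the dienolate of ethyl tiglate (C4–C7) at C3–C4, C8 is added by dibromo-olefination, the bromoalkyne is hydrochlorinated to the Z-bromochlorovinyl group, C1/C2 are halogenated, and the oxirane is formed last.
Stereochemistry: C3 (R) from the catalytic enantioselective aldol; C2 (R) relayed from C3 through a titanium alkoxide with a matched chiral ligand; C5 (S)/C6 (R) from vanadium epoxidation directed by the C3 hydroxyl; E-C5=C6 from the aldol and 7Z from anti-addition of HCl.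

Key step: step 10

Remark 1: the (R,R)-bisphosphoramide is assumed to expose the Re face of methacrolein, which gives the (R)-carbinol; should Mosher ester analysis of 6 show the opposite, the (S,S)-catalyst is used with nothing else changed.
Remark 2: of the two enantiomers of the Schiff-base ligand in step 10, the one built from the (S)-amino alcohol is assumed to be matched with the (3R)-carbinol; if it is not, its mirror image is used.

**Steps**

Step 1
Reactants: 1 ethyl tiglate [ethyl (E)-2-methylbut-2-enoate]
Product: 3 tert-butyl[(1-ethoxy-2-methylbuta-1,3-dien-1-yl)oxy]dimethylsilane, via lithium dienolate 2 (not isolated)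
Conditions: LiN(iPr)2 (1.1 equiv), DMPU, THF, −78 °C; then TBSCl, −78 °C → rt
Reagents that add atoms: tert-butyldimethylsilyl chloride (TBSCl), CC(C)(C)[Si](C)(C)Cl
Why: Kinetic γ-deprotonation of the enoate by the amide base in the presence of the polar cosolvent gives the extended dienolate, which the silyl chloride traps on oxygen (dienolate O-silylation) to give the vinylketene silyl acetal, whose ketene-acetal geometry is irrelevant for step 2.

Step 2
Reactants: 3 tert-butyl[(1-ethoxy-2-methylbuta-1,3-dien-1-yl)oxy]dimethylsilane; 4 methacrolein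
Product: 6 ethyl (R,E)-5-hydroxy-2,6-dimethylhepta-2,6-dienoate, via trichlorosilyl aldolate 5 (not isolated)
Conditions: SiCl4 (1.1 equiv), (R,R)-bisphosphoramide [two 1,1'-binaphthyl-2,2'-diamine-derived phosphoramide units joined by a pentane-1,5-diyl tether] (2 mol %), iPr2NEt (10 mol %), CH2Cl2, −78 °C; then aq. NaHCO3
Reagents that add atoms: none
Why: In this Lewis-base-catalysed, SiCl4-mediated vinylogous Mukaiyama aldol the phosphoramide-bound trichlorosilyl cation activates the enal for 1,2-addition, the dienolate attacks through its unhindered γ-carbon to form C3–C4 and the E-C5=C6 alkene, and the chiral pocket should expose the Re face of the aldehyde so that C3 is (R), to be confirmed by Mosher ester analysis.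

Step 3
Reactants: 6 ethyl (R,E)-5-hydroxy-2,6-dimethylhepta-2,6-dienoate
Product: 7 ethyl (R,E)-5-[(tert-butyldimethylsilyl)oxy]-2,6-dimethylhepta-2,6-dienoate
Conditions: TBSCl, imidazole, DMF, rt
Reagents that add atoms: tert-butyldimethylsilyl chloride (TBSCl), CC(C)(C)[Si](C)(C)Cl
Why: Imidazole-promoted silylation of the secondary alcohol is routine and is needed because the free carbinol would be brominated by the phosphine/CBr4 system of step 6 and would consume base in step 7.

Step 4
Reactants: 7 ethyl (R,E)-5-[(tert-butyldimethylsilyl)oxy]-2,6-dimethylhepta-2,6-dienoate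
Product: 8 (R,E)-5-[(tert-butyldimethylsilyl)oxy]-2,6-dimethylhepta-2,6-dien-1-ol
Conditions: iBu2AlH (2.2 equiv), CH2Cl2, −78 °C; then aq. potassium sodium tartrate
Reagents that add atoms: none
Why: Two equivalents of the aluminium hydride reduce the α,β-unsaturated ester by clean 1,2-reduction to the allylic alcohol at low temperature without touching the silyl ether or either alkene.

Step 5
Reactants: 8 (R,E)-5-[(tert-butyldimethylsilyl)oxy]-2,6-dimethylhepta-2,6-dien-1-ol
Product: 9 (R,E)-5-[(tert-butyldimethylsilyl)oxy]-2,6-dimethylhepta-2,6-dienal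
Conditions: MnO2 (excess), CH2Cl2, rt
Reagents that add atoms: none
Why: Heterogeneous MnO2 oxidation is selective for allylic alcohols and should give the enal without over-oxidation or loss of the E geometry.

Step 6
Reactants: 9 (R,E)-5-[(tert-butyldimethylsilyl)oxy]-2,6-dimethylhepta-2,6-dienal; 10 carbon tetrabromide
Product: 11 tert-butyl{[(3R,5E)-8,8-dibromo-2,6-dimethylocta-1,5,7-trien-3-yl]oxy}dimethylsilane
Conditions: PPh3, Zn dust, CH2Cl2, rt (10 premixed with PPh3 and Zn before 9 is added)
Reagents that add atoms: none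
Why: In this Corey–Fuchs (Ramirez) dibromo-olefination the dibromomethylene ylide formed from PPh3, CBr4 and zinc undergoes a Wittig reaction with the enal to add C8, and the zinc variant keeps the medium free of acid so that the silyl ether survives.

Step 7
Reactants: 11 tert-butyl{[(3R,5E)-8,8-dibromo-2,6-dimethylocta-1,5,7-trien-3-yl]oxy}dimethylsilane
Product: 12 tert-butyl{[(3R,5E)-8-bromo-2,6-dimethylocta-1,5-dien-7-yn-3-yl]oxy}dimethylsilane
Conditions: NaN(SiMe3)2 (1.05 equiv), THF, −78 °C
Reagents that add atoms: none
Why: E2 dehydrobromination of the 1,1-dibromoalkene by one equivalent of the hindered amide base removes the C7 hydrogen together with the bromide anti to it and stops at the 1-bromoalkyne, because this base cannot carry out metal–halogen exchange.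

Step 8
Reactants: 12 tert-butyl{[(3R,5E)-8-bromo-2,6-dimethylocta-1,5-dien-7-yn-3-yl]oxy}dimethylsilane
Product: 13 tert-butyl{[(3R,5E,7Z)-8-bromo-7-chloro-2,6-dimethylocta-1,5,7-trien-3-yl]oxy}dimethylsilane
Conditions: Pd(OAc)2 (5 mol %), LiCl (3 equiv), AcOH, rt
Reagents that add atoms: lithium chloride (LiCl), [Li+].[Cl-]
Why: Palladium-catalysed hydrochlorination of a 1-bromoalkyne proceeds by trans-chloropalladation with divalent palladium (chloride to C7, palladium to the bromine-bearing C8) and protonolysis of the C8–Pd bond by acetic acid, a net anti-addition of HCl that places Cl cis to Br (7Z); any partial loss of the silyl ether in acetic acid is harmless because step 9 removes it.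

Step 9
Reactants: 13 tert-butyl{[(3R,5E,7Z)-8-bromo-7-chloro-2,6-dimethylocta-1,5,7-trien-3-yl]oxy}dimethylsilane
Product: 14 (3R,5E,7Z)-8-bromo-7-chloro-2,6-dimethylocta-1,5,7-trien-3-ol
Conditions: HF·pyridine, pyridine, THF, 0 °C → rt
Reagents that add atoms: none
Why: Buffered acidic fluoride cleaves the silyl ether, and a basic fluoride source is avoided because the C8 hydrogen is anti to the C7 chlorine, so base could eliminate HCl back to the bromoalkyne.

Step 10
Reactants: 14 (3R,5E,7Z)-8-bromo-7-chloro-2,6-dimethylocta-1,5,7-trien-3-ol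
Product: 15 (2R,3R,5E,7Z)-2,8-dibromo-1,7-dichloro-2,6-dimethylocta-5,7-dien-3-ol
Conditions: NBS (1.05 equiv), ClTi(OiPr)3 (1.1 equiv), chiral tridentate Schiff-base diol ligand [imine of a 3,5-disubstituted salicylaldehyde with an (S)-2-amino-1,1-diarylalkan-1-ol] (30 mol %), hexanes, −20 °C
Reagents that add atoms: N-bromosuccinimide (NBS), O=C1CCC(=O)N1Br; chlorotitanium triisopropoxide ClTi(OiPr)3, CC(C)O[Ti](Cl)(OC(C)C)OC(C)C
Why: The C3 hydroxyl of 14 exchanges onto tetravalent titanium that also carries the chiral Schiff-base diol and chloride, NBS transfers Br+ to the tethered C1=C2 alkene, and the bromonium ion is opened at the distal primary carbon C1 by titanium-bound chloride delivered inside the complex (anti addition), which leaves bromine on the tertiary carbon C2. The closest known reaction type is the titanium/Schiff-base-mediated bromochlorination of allylic alcohols with NBS and a chlorotitanium alkoxide, which places bromine proximal and chlorine distal to the carbinol also on 2-substituted allylic alcohols; here it is applied to a secondary carbinol. No ring is closed, and C2–Br and C1–Cl are the only bonds formed. The one new stereocentre, C2, is set by the face on which the bromonium ion forms, which is fixed by the alkoxide–titanium tether from the existing (3R) centre inside the pocket of the matched ligand and should give (2R), with bromine anti to the hydroxyl in the C1–C4 zigzag. The step needs chemoselectivity for C1=C2 over C5=C6 and C7=C8, secured because only C1=C2 is allylic to the bound alkoxide and electron-rich whereas C5=C6 is homoallylic and deactivated by conjugation to the dihalovinyl group (which also disfavours 5-endo bromoetherification), and it needs anti-Markovnikov regioselectivity, secured by intramolecular chloride delivery in a non-polar solvent that keeps free chloride out.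

Step 11
Reactants: 15 (2R,3R,5E,7Z)-2,8-dibromo-1,7-dichloro-2,6-dimethylocta-5,7-dien-3-ol
Product: 16 (2R,3R,5S,6R,7Z)-2,8-dibromo-1,7-dichloro-5,6-epoxy-2,6-dimethyloct-7-en-3-ol (CNP0151438.1)
Conditions: VO(acac)2 (5 mol %), tBuOOH (anhydrous, in decane, 1.5 equiv), CH2Cl2, 0 °C → rt
Reagents that add atoms: tert-butyl hydroperoxide, CC(C)(C)OO
Why: In this hydroxyl-directed epoxidation the C3 alkoxide binds the tert-butylperoxo complex of pentavalent vanadium and oxygen is delivered through a chair-like transition state, with the bulky C2 substituent equatorial and the C6 methyl cis to C4 reinforcing the bias, to the face of the homoallylic E-C5=C6 alkene that gives the 3,5-syn trans-oxirane (5S,6R), while the dihalovinyl alkene is too electron-poor to react and the neutral medium leaves the bromohydrin open.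

**Compound list**

1 | ethyl tiglate [ethyl (E)-2-methylbut-2-enoate] | C/C=C(\C)C(=O)OCC | starting material
2 | lithium dienolate of ethyl tiglate (not isolated) | [Li+].C=CC(C)=C([O-])OCC | intermediate
3 | tert-butyl[(1-ethoxy-2-methylbuta-1,3-dien-1-yl)oxy]dimethylsilane | C=CC(C)=C(OCC)O[Si](C)(C)C(C)(C)C | intermediate
4 | methacrolein | C=C(C)C=O | starting material
5 | ethyl (R,E)-2,6-dimethyl-5-[(trichlorosilyl)oxy]hepta-2,6-dienoate (not isolated) | C=C(C)[C@H](O[Si](Cl)(Cl)Cl)C/C=C(C)/C(=O)OCC | intermediate
6 | ethyl (R,E)-5-hydroxy-2,6-dimethylhepta-2,6-dienoate | C=C(C)[C@H](O)C/C=C(C)/C(=O)OCC | intermediate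
7 | ethyl (R,E)-5-[(tert-butyldimethylsilyl)oxy]-2,6-dimethylhepta-2,6-dienoate | C=C(C)[C@H](O[Si](C)(C)C(C)(C)C)C/C=C(C)/C(=O)OCC | intermediate
8 | (R,E)-5-[(tert-butyldimethylsilyl)oxy]-2,6-dimethylhepta-2,6-dien-1-ol | C=C(C)[C@H](O[Si](C)(C)C(C)(C)C)C/C=C(C)/CO | intermediate
9 | (R,E)-5-[(tert-butyldimethylsilyl)oxy]-2,6-dimethylhepta-2,6-dienal | C=C(C)[C@H](O[Si](C)(C)C(C)(C)C)C/C=C(C)/C=O | intermediate
10 | carbon tetrabromide | BrC(Br)(Br)Br | starting material
11 | tert-butyl{[(3R,5E)-8,8-dibromo-2,6-dimethylocta-1,5,7-trien-3-yl]oxy}dimethylsilane | C=C(C)[C@H](O[Si](C)(C)C(C)(C)C)C/C=C(C)/C=C(Br)Br | intermediate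
12 | tert-butyl{[(3R,5E)-8-bromo-2,6-dimethylocta-1,5-dien-7-yn-3-yl]oxy}dimethylsilane | C=C(C)[C@H](O[Si](C)(C)C(C)(C)C)C/C=C(C)/C#CBr | intermediate
13 | tert-butyl{[(3R,5E,7Z)-8-bromo-7-chloro-2,6-dimethylocta-1,5,7-trien-3-yl]oxy}dimethylsilane | C=C(C)[C@H](O[Si](C)(C)C(C)(C)C)C/C=C(C)/C(Cl)=C/Br | intermediate
14 | (3R,5E,7Z)-8-bromo-7-chloro-2,6-dimethylocta-1,5,7-trien-3-ol | C=C(C)[C@H](O)C/C=C(C)/C(Cl)=C/Br | intermediate
15 | (2R,3R,5E,7Z)-2,8-dibromo-1,7-dichloro-2,6-dimethylocta-5,7-dien-3-ol | C[C@](Br)(CCl)[C@H](O)C/C=C(C)/C(Cl)=C/Br | intermediate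
16 | (2R,3R,5S,6R,7Z)-2,8-dibromo-1,7-dichloro-5,6-epoxy-2,6-dimethyloct-7-en-3-ol (CNP0151438.1) | C[C@](Br)(CCl)[C@H](O)C[C@@H]1O[C@@]1(C)/C(Cl)=C/Br | target

Total step count: 11
Longest linear sequence: 11 steps (from 1 to 16)

**Steps most likely to fail**

Step 10. Bromine may be delivered to the wrong face of C1=C2 if the (3R) centre overrides both ligand enantiomers. Halonium formation may also drift to C5=C6 with capture by the C3 oxygen, or free chloride may open the bromonium ion in the Markovnikov sense. The fallback sets out from 3 and returns at 15. It installs the halogens before C3 is a stereocentre, on a primary 2-substituted allylic alcohol of the class for which the titanium-mediated bromochlorination is established. Commercial 2-methylprop-2-en-1-ol is treated with NBS, ClTi(OiPr)3 and the ligand enantiomer that gives (R)-2-bromo-3-chloro-2-methylpropan-1-ol F1. Dess–Martin oxidation gives the non-enolisable (R)-2-bromo-3-chloro-2-methylpropanal F2. A BF3·OEt2-promoted vinylogous Mukaiyama aldol with 3 then forms C3–C4 and should give ethyl (2E,5R,6R)-6-bromo-7-chloro-5-hydroxy-2,6-dimethylhept-2-enoate F3. The carbinol configuration now comes from polar Felkin–Anh attack anti to the C–Br bond, and a minor epimer would be removed by chromatography. The operations of steps 3 to 9 are then repeated on the halogenated series: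
- silylation to ethyl (2E,5R,6R)-6-bromo-5-[(tert-butyldimethylsilyl)oxy]-7-chloro-2,6-dimethylhept-2-enoate F4;
- iBu2AlH reduction to (2E,5R,6R)-6-bromo-5-[(tert-butyldimethylsilyl)oxy]-7-chloro-2,6-dimethylhept-2-en-1-ol F5;
- MnO2 oxidation to (2E,5R,6R)-6-bromo-5-[(tert-butyldimethylsilyl)oxy]-7-chloro-2,6-dimethylhept-2-enal F6;
- dibromo-olefination to tert-butyl{[(2R,3R,5E)-2,8,8-tribromo-1-chloro-2,6-dimethylocta-5,7-dien-3-yl]oxy}dimethylsilane F7;
- dehydrobromination with NaN(SiMe3)2 at −78 °C (kept cold to spare the tertiary bromide) to tert-butyl{[(2R,3R,5E)-2,8-dibromo-1-chloro-2,6-dimethyloct-5-en-7-yn-3-yl]oxy}dimethylsilane F8;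
- palladium-catalysed hydrochlorination to tert-butyl{[(2R,3R,5E,7Z)-2,8-dibromo-1,7-dichloro-2,6-dimethylocta-5,7-dien-3-yl]oxy}dimethylsilane F9;
- HF·pyridine desilylation to 15.

Step 11. Oxygen transfer to the conjugated, electron-poor C5=C6 alkene may be slow or poorly face-selective, and the Lewis-acidic vanadium may open the new vinyl oxirane with the C3 hydroxyl. The fallback sets out from 15 and returns at 16, and replaces the hydroxyl relay by reagent control. 15 is silylated (Et3SiOTf, 2,6-lutidine, CH2Cl2, −78 °C) to triethyl{[(2R,3R,5E,7Z)-2,8-dibromo-1,7-dichloro-2,6-dimethylocta-5,7-dien-3-yl]oxy}silane F10. This removes the alkoxide that could close the bromohydrin at the basic pH of the next operation and the nucleophile that could open the oxirane. Shi epoxidation follows, with KHSO5 and K2CO3 buffer in MeCN/dimethoxymethane/water at 0 °C. The catalyst is the L-fructose-derived enantiomer of the chiral ketone, the mirror image of the common D-fructose-derived one, chosen from the spiro transition-state model for an E-trisubstituted alkene. It should give triethyl{[(2R,3R,5S,6R,7Z)-2,8-dibromo-1,7-dichloro-5,6-epoxy-2,6-dimethyloct-7-en-3-yl]oxy}silane F11. HF·pyridine then frees the carbinol and gives 16.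

Step 2. Enantioselectivity may be insufficient, the dienolate may attack through its α-carbon, or the small, polymerisable enal may oligomerise. The fallback sets out from 4 and returns at 6. Allylboration of 4 with the B-allyldiisopinocampheylborane derived from (−)-α-pinene (Re-face attack, Et2O, −78 °C, then NaOH/H2O2) gives (R)-2-methylhexa-1,5-dien-3-ol F12. Cross-metathesis of its monosubstituted alkene with excess ethyl methacrylate (second-generation Hoveyda–Grubbs catalyst, CH2Cl2, 40 °C) should give the E-trisubstituted enoate 6 directly, the hindered 1,1-disubstituted isopropenyl alkene being left alone.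

**Further compounds**

F1 | step 10 | (R)-2-bromo-3-chloro-2-methylpropan-1-ol | C[C@](Br)(CCl)CO
F2 | step 10 | (R)-2-bromo-3-chloro-2-methylpropanal | C[C@](Br)(CCl)C=O
F3 | step 10 | ethyl (2E,5R,6R)-6-bromo-7-chloro-5-hydroxy-2,6-dimethylhept-2-enoate | C[C@](Br)(CCl)[C@H](O)C/C=C(C)/C(=O)OCC
F4 | step 10 | ethyl (2E,5R,6R)-6-bromo-5-[(tert-butyldimethylsilyl)oxy]-7-chloro-2,6-dimethylhept-2-enoate | C[C@](Br)(CCl)[C@H](O[Si](C)(C)C(C)(C)C)C/C=C(C)/C(=O)OCC
F5 | step 10 | (2E,5R,6R)-6-bromo-5-[(tert-butyldimethylsilyl)oxy]-7-chloro-2,6-dimethylhept-2-en-1-ol | C[C@](Br)(CCl)[C@H](O[Si](C)(C)C(C)(C)C)C/C=C(C)/CO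
F6 | step 10 | (2E,5R,6R)-6-bromo-5-[(tert-butyldimethylsilyl)oxy]-7-chloro-2,6-dimethylhept-2-enal | C[C@](Br)(CCl)[C@H](O[Si](C)(C)C(C)(C)C)C/C=C(C)/C=O
F7 | step 10 | tert-butyl{[(2R,3R,5E)-2,8,8-tribromo-1-chloro-2,6-dimethylocta-5,7-dien-3-yl]oxy}dimethylsilane | C[C@](Br)(CCl)[C@H](O[Si](C)(C)C(C)(C)C)C/C=C(C)/C=C(Br)Br
F8 | step 10 | tert-butyl{[(2R,3R,5E)-2,8-dibromo-1-chloro-2,6-dimethyloct-5-en-7-yn-3-yl]oxy}dimethylsilane | C[C@](Br)(CCl)[C@H](O[Si](C)(C)C(C)(C)C)C/C=C(C)/C#CBr
F9 | step 10 | tert-butyl{[(2R,3R,5E,7Z)-2,8-dibromo-1,7-dichloro-2,6-dimethylocta-5,7-dien-3-yl]oxy}dimethylsilane | C[C@](Br)(CCl)[C@H](O[Si](C)(C)C(C)(C)C)C/C=C(C)/C(Cl)=C/Br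
F10 | step 11 | triethyl{[(2R,3R,5E,7Z)-2,8-dibromo-1,7-dichloro-2,6-dimethylocta-5,7-dien-3-yl]oxy}silane | C[C@](Br)(CCl)[C@H](O[Si](CC)(CC)CC)C/C=C(C)/C(Cl)=C/Br
F11 | step 11 | triethyl{[(2R,3R,5S,6R,7Z)-2,8-dibromo-1,7-dichloro-5,6-epoxy-2,6-dimethyloct-7-en-3-yl]oxy}silane | C[C@](Br)(CCl)[C@H](O[Si](CC)(CC)CC)C[C@@H]1O[C@@]1(C)/C(Cl)=C/Br
F12 | step 2 | (R)-2-methylhexa-1,5-dien-3-ol | C=C(C)[C@H](O)CC=C
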